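The data are calculated on assumed constants, noise included.

**Time fixed.** At 150 s I compared the runs by one number: f, the share of the charged X found as Q, which is cQ over the X charge. The field calls this the yield at fixed time. It is also the chance that one X molecule sits as Q at that moment.

| flask | X | E | time |
|---|---|---|---|
| birch | 50.0 mM | 100 mM |  |
| oak | 50.0 mM | 150 mM |  |
| larch | 25.0 mM | 100 mM |  |
| alder | 50.0 mM | 240 mM | 150 s |

| run | time / s | [Q] / mM |
|---|---|---|
| birch run | 6.0 | 0.8 |
| birch run | 9.5 | 2.1 |
| birch run | 15 | 3.2 |
| birch run | 24 | 4.1 |
| birch run | 38 | 6.9 |
| birch run | 60 | 8.5 |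
| birch run | 95 | 10.4 |
| birch run | 150 | 13.1 |
| oak run | 6.0 | 1.8 |
| oak run | 9.5 | 2.2 |
| oak run | 15 | 3.4 |
| oak run | 24 | 5.6 |
| oak run | 38 | 7.6 |
| oak run | 60 | 10.0 |
| oak run | 95 | 13.0 |
| oak run | 150 | 15.5 |
| larch run | 6.0 | 0.1 |
| larch run | 9.5 | 0.5 |
| larch run | 15 | 2.0 |
| larch run | 24 | 1.7 |
| larch run | 38 | 3.8 |
| larch run | 60 | 4.3 |
| larch run | 95 | 6.0 |
| larch run | 150 | 7.0 |

(scatter of a reading: 0.5 mM)

- Overall: X + E -> Q.
- Constant volume, constant temperature.
- Readings of a species count what is bound in complexes too.
- "The second partner" is E.
- An order is taken over about fifteen percent of the charge, up and down.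

1. order of the initial rate in [E], near the charge of the birch run, the rate being that where two percent of its X are Q
2. order of the initial rate in [X], near the charge of the birch run, the rate being that where two percent of its X are Q (one fixed amount of Q, the same in the runs compared)
3. Q in the alder run at 150 s, as a share of the X charged

**Bench rule.** The bench rule is pseudo-first-order: at a fixed time, the chance for one X molecule ignores the X charge and grows in step with cE. Birch gave 26.2%. Larch, with half the X, gave 28.0%. The gap of 1.8 percentage points is less than the scatter of 2.00% on the larch share, so the first part of the rule held between these two flasks. The second part put alder at 62.9%.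

**The border.** Oak tested that second part. Its cE stood 1.50 times that of birch, so the rule asked for 39.3%. Oak read 31.0%, which is less than that. The share had grown by a factor of 1.18, not 1.50. So I replaced the rule with the yield exponent n, the logarithm of the ratio of shares over the logarithm of the ratio of cE between two flasks. From birch to oak I read 0.415, with a scatter of about 0.123.

**My reckoning.** The cE of alder stood 1.60 times that of oak, a step beyond the one that gave n. Carrying n across it, I committed to 37.7%. For the orders I used the same ratio of late readings, though these are not initial rates. That gave 0.415 in cE and, from larch against birch, 0.904 in cX.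

**The forecast.** The forecast gave an order of 0.8 in cE, an order of 1.4 in cX and 38% for alder, saying “The curves bend far too early for simple depletion”. Alder gave 33.2%.

    X + E ⇌ Q + L (0.1250 M⁻¹ s⁻¹, 0.04520 M⁻¹ s⁻¹)
    X + E ⇌ XE, settled at all times (16.70 M⁻¹)
    Q → Gy (0.006280 s⁻¹)

**Exponent again.** That share is 16.6 mM of Q. Near the birch charge, the initial rate had order 0.56 in cE and 0.90 in cX. Read again from oak to alder, the yield exponent came to 0.144, less than the 0.415 read from birch to oak.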